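## The problem

Erypoegin F (20) is a flat, fully aromatic 2-arylbenzofuran-3-carbaldehyde with no stereocentre, so the whole difficulty is regiochemical and chemoselective. Ring A (the benzo ring) carries three contiguous substituents, the furan oxygen at C7a, the 3-methylbut-2-enyl (prenyl) group at C7 and the methoxy group at C6, so the prenyl group must be placed between two oxygens and nowhere else. Ring B (the furan) carries a free 2,4-dihydroxyphenyl ring (ring D) at C2 and the formyl group at C3, and the formyl carbon is the hardest atom to place: an electrophilic formylation would have to choose C3 over the far more nucleophilic resorcinol positions and the trisubstituted alkene. The prenyl alkene excludes hydrogenolysis, electrophilic halogen and strong acid, and with a free ortho phenol it closes to a chroman under acid. The resorcinol ring and any 3-hydroxybenzofuran intermediate oxidise easily, and the 6-OMe group rules out methyl ethers as phenol protection. The feature that opens the problem is that the formyl carbon and the 2'-oxygen of ring D are 1,5-related through C3–C2–C1'–C2'. The hydroxy aldehyde is thus the open form of a six-membered lactol, and the corresponding lactone is a coumestan whose pyranone is ring C. The C3 carbon can therefore enter as carbon monoxide at a site fixed beforehand by a leaving group.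

## Retrosynthesis

**20 back to 18.** No skeletal bond is cut. The C–H bond of the formyl group is exchanged for a C–O bond to the 2'-oxygen, which leads through lactol 19 to coumestan 18. This is preferred over a direct formylation of a 2-arylbenzofuran, which has no means of finding C3. It is also preferred over a reductive carbonylation to the aldehyde, which would leave a deprotection to be done on a hydroxy aldehyde. Lactone 18 is a stable intermediate exactly one oxidation level above the target. The forward step must stop a hydride reduction of an aryl lactone at the lactol stage and leave the alkene alone.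

**18 back to 16 and 17.** The C3–C(=O) bond and the C(=O)–O2' bond of ring C are cut together, which removes the ring and releases carbon monoxide 17. A C3 ester followed by a separate lactonisation would cost a step, and a C3 carbanion plus a carboxylating agent cannot be made next to two free phenols. Precursor 16 has one ring less and carries a triflate at C3. The forward reaction asks zerovalent palladium to insert into an electron-rich heteroaryl triflate in the presence of two free phenols and a remote alkene.

**16 back to 15 and 13.** Two acetal C–O bonds (the protecting groups of ring D) and the O–S bond of the triflate are cut, giving ketone 13. A triflate is chosen over a 3-halide because it comes from a carbonyl group, whereas a halide would need electrophilic halogenation, which the prenyl alkene and ring D would not survive. Methoxymethyl ethers are chosen because mild acid removes them without touching the triflate or the 6-OMe group. The forward steps ask for O-selective sulfonylation of an ambident enolate, which the aromatic benzofuran-3-olate should guarantee, and for an acid deprotection that spares the alkene.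

**13 back to 10 and 12.** The C2–C1' bond is cut at the sp3 carbon next to the ketone. The same carbonyl group first activates C2 for arylation and then becomes the triflate, whereas a cross-coupling at C2 of a preformed benzofuran would need separate metallation and separate oxygenation of C3. Benzofuranone 10 and aryl bromide 12 are both simple; 12 is the bis(methoxymethyl) ether of 4-bromoresorcinol 11. The forward reaction is a palladium-catalysed ketone α-arylation with a hindered, electron-rich bromide.

**10 back to 8, then to 5 and 6.** The O1–C2 bond is cut first: an intramolecular etherification of chlorophenol ketone 9, which arises from 8 by loss of the acetal. Then the aryl–carbonyl bond C3a–C3 is cut, giving aryllithium 7 (from 5) and Weinreb amide 6. Friedel–Crafts or Hoesch acylation of the prenylated arene is rejected because its acid would cyclise the prenyl group onto the neighbouring phenol. Lithiation ortho to the acetal ether places the acyl group under basic conditions and at the right oxidation level.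

**5 back to 2 and 3, then to 1.** The aryl–CH2 bond at the carbon between the two oxygens is cut, giving aryllithium 4 (from 2) and prenyl bromide 3. Ether 2 is the protected form of 3-methoxyphenol 1. Claisen chemistry would deliver the reversed (1,1-dimethylallyl) group and Friedel–Crafts prenylation a mixture. Cooperative ortho-direction by the two oxygens makes this position the most acidic on the ring.

## Roads not taken

Alternative 1: The furan ring is cut at C3–C3a and O1–C7a. In the forward sense the β-ketoester ethyl 3-[2,4-bis(methoxymethoxy)phenyl]-3-oxopropanoate A3 is joined to the dihaloarene 2-bromo-1-iodo-4-methoxy-3-(3-methylbut-2-enyl)benzene A2 under CuI (monovalent copper) catalysis. C-arylation occurs at the iodide and then O-arylation of the enol at the bromide, giving ethyl 2-[2,4-bis(methoxymethoxy)phenyl]-6-methoxy-7-(3-methylbut-2-enyl)benzofuran-3-carboxylate A1.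
- Merits: it is more convergent than the chosen plan, makes ring B and installs the C3 carbon in one operation, needs no carbon monoxide, and avoids both the air-sensitive 2-arylbenzofuranone 13 and a triflate next to a free phenol. In these respects it is the better road.
- Weak points: A2 has four contiguous substituents, and its two halogens must be introduced without electrophilic halogen touching the alkene. The O-arylation must occur at a bromide flanked on both sides. The basic copper conditions invite retro-Claisen cleavage of A3. Ester A1 is a vinylogous carbonate that still needs reduction, reoxidation and deprotection.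
- Comparison: the chosen plan sets against this a ring A made by two ortho-lithiations of an unambiguous arene and a C3 carbon that arrives at the oxidation level of a lactone, one hydride from the target.

Alternative 2: Ring A is cut at C4–C5. In the forward sense the methyl ketone enolate of 5-[2,4-bis(methoxymethoxy)phenyl]-2-(6-methyl-2-oxohept-5-en-3-yl)furan-3-carbaldehyde A5 adds to its own aldehyde. Dehydration and enolisation then give 2-[2,4-bis(methoxymethoxy)phenyl]-7-(3-methylbut-2-enyl)benzofuran-6-ol A4.
- Merits: the 6-oxygen and 7-prenyl pattern is fixed by connectivity, with no dependence on lithiation regiochemistry. Here it is safer than step 3 of the chosen route.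
- Weak points: A5 is a 2,3,5-trisubstituted furan with a branched, prenylated side chain and would take many steps. Phenol A4 carries a free hydroxyl ortho to the prenyl group, which is the chroman-forming arrangement, until it is methylated. A4 also has no C3 carbon, so the formyl group must come from an electrophilic formylation that competes with the activated ring D and the alkene under conditions that also threaten the acetals.
- Comparison: this is the problem the chosen plan removes by letting a triflate dictate the site.

Alternative 3: Ring A is cut at C5–C6. In the forward sense the silyl ketene acetal 2-[1-(tert-butyldimethylsilyloxy)-1-methoxy-5-methylhexa-1,4-dien-2-yl]-3-vinylfuran A7 undergoes thermal disrotatory 6π closure. Elimination of the silyloxy group then aromatises the new ring and gives 6-methoxy-7-(3-methylbut-2-enyl)benzofuran A6.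
- Merits: A6 is reached regiospecifically and is small. Arylation at C2 of a benzofuran such as A6 by lithiation and cross-coupling is well precedented, arguably better than the α-arylation of step 6.
- Weak points: the closure of A7 must dearomatise the furan and will need high temperature, and A7 itself is a sensitive ketene acetal that must be made with a defined position of the vinyl group. A6 lacks both the aryl group and the formyl group. C3 must be functionalised electrophilically once the resorcinol ring is attached, or halogenated in the presence of the alkene.
- Comparison: it would be longer after the key step than the chosen plan, which needs only one reduction after ring C is closed.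

Key step: step 9

Assumption: lactol 19 and hydroxy aldehyde 20 are ring–chain tautomers that equilibrate on work-up, the open form 20 in which the compound is formulated is the one isolated, and ketone 13 and lactol 19 are racemic at a centre that is lost.

Step 1
Reactants: 1 3-methoxyphenol
Product: 2 1-methoxy-3-(methoxymethoxy)benzene
Conditions: MOMCl, i-Pr2NEt, CH2Cl2, 0 °C to rt
Reagents that add atoms: chloromethyl methyl ether (MOMCl), COCCl
Why: O-alkylation of the phenol with an α-chloro ether (Williamson type); the acetal ether protects the phenol and serves as the directing group for both ortho-lithiations that follow.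

Step 2
Reactants: 2 1-methoxy-3-(methoxymethoxy)benzene; 3 1-bromo-3-methylbut-2-ene
Product: 5 1-methoxy-3-(methoxymethoxy)-2-(3-methylbut-2-enyl)benzene, via aryllithium 4 (not isolated)
Conditions: n-BuLi, THF, 0 °C to rt; then CuBr·SMe2 (10 mol %), 3, −78 °C to rt
Reagents that add atoms: none
Why: Directed ortho-metalation removes the proton between the two oxygens, the most acidic on the ring; copper-catalysed allylic substitution of the aryllithium should give the linear prenyl arene, since the 2,6-disubstituted aryl group cannot easily reach the tertiary allyl terminus.

Step 3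
Reactants: 5 1-methoxy-3-(methoxymethoxy)-2-(3-methylbut-2-enyl)benzene; 6 2-chloro-N-methoxy-N-methylacetamide
Product: 8 2-chloro-1-[4-methoxy-2-(methoxymethoxy)-3-(3-methylbut-2-enyl)phenyl]ethanone, via aryllithium 7 (not isolated)
Conditions: n-BuLi, THF, 0 °C; then 6, −78 to 0 °C; aq. NH4Cl
Reagents that add atoms: none
Why: A second directed ortho-metalation should go ortho to the acetal ether, a stronger director than the methoxy group; Weinreb ketone synthesis with the chelated tetrahedral adduct prevents over-addition and releases the chloromethyl ketone on work-up.

Step 4
Reactants: 8 2-chloro-1-[4-methoxy-2-(methoxymethoxy)-3-(3-methylbut-2-enyl)phenyl]ethanone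
Product: 10 6-methoxy-7-(3-methylbut-2-enyl)benzofuran-3(2H)-one, via free phenol chloroketone 9 (not isolated)
Conditions: HCl (cat.), MeOH, 40 °C; then NaOAc, MeOH, reflux
Reagents that add atoms: none
Why: Acid-catalysed acetal methanolysis, assisted by the ortho carbonyl group, frees the phenol; buffered with acetate it closes by intramolecular Williamson etherification (5-exo-tet), the classical coumaranone synthesis. Adding acetate before heating keeps the freed phenol from cyclising onto the prenyl group.

Step 5
Reactants: 11 4-bromoresorcinol (4-bromobenzene-1,3-diol)
Product: 12 1-bromo-2,4-bis(methoxymethoxy)benzene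
Conditions: MOMCl, i-Pr2NEt, CH2Cl2, 0 °C to rt
Reagents that add atoms: chloromethyl methyl ether (MOMCl), COCCl
Why: Double O-alkylation of the two phenols; acetal ethers tolerate the basic coupling and enolate steps and are later removed by mild acid, which the prenyl group and the 6-OMe group survive.

Step 6
Reactants: 10 6-methoxy-7-(3-methylbut-2-enyl)benzofuran-3(2H)-one; 12 1-bromo-2,4-bis(methoxymethoxy)benzene
Product: 13 2-[2,4-bis(methoxymethoxy)phenyl]-6-methoxy-7-(3-methylbut-2-enyl)benzofuran-3(2H)-one (racemic at C2)
Conditions: Pd2(dba)3 (2.5 mol %), XPhos (2-dicyclohexylphosphino-2',4',6'-triisopropylbiphenyl, 6 mol %), K3PO4, toluene, 90 °C, argon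
Reagents that add atoms: none
Why: Palladium-catalysed ketone α-arylation (Buchwald–Hartwig type): oxidative addition of the aryl bromide, binding of the enolate and C–C reductive elimination. The C2–H, whose conjugate base is an aromatic benzofuran-3-olate, is acidic enough for K3PO4, which limits aldol self-condensation, and the ortho-substituted aryl group should block a second arylation. The new C2 stereocentre is formed racemic and is of no consequence, as the next step removes it.

Step 7
Reactants: 13 2-[2,4-bis(methoxymethoxy)phenyl]-6-methoxy-7-(3-methylbut-2-enyl)benzofuran-3(2H)-one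
Product: 15 2-[2,4-bis(methoxymethoxy)phenyl]-6-methoxy-7-(3-methylbut-2-enyl)benzofuran-3-yl trifluoromethanesulfonate, via potassium benzofuran-3-olate 14 (not isolated)
Conditions: KN(SiMe3)2, THF, −78 °C; then PhNTf2, −78 °C to rt; aq. NH4Cl
Reagents that add atoms: N-phenylbis(trifluoromethanesulfonimide) (PhNTf2), O=S(=O)(N(c1ccccc1)S(=O)(=O)C(F)(F)F)C(F)(F)F
Why: Enolate O-sulfonylation: deprotonation gives the aromatic benzofuran-3-olate, which reacts at oxygen with the triflyl donor; the imide reagent is used because triflic anhydride would attack the acetal ethers and the alkene.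

Step 8
Reactants: 15 2-[2,4-bis(methoxymethoxy)phenyl]-6-methoxy-7-(3-methylbut-2-enyl)benzofuran-3-yl trifluoromethanesulfonate
Product: 16 2-(2,4-dihydroxyphenyl)-6-methoxy-7-(3-methylbut-2-enyl)benzofuran-3-yl trifluoromethanesulfonate
Conditions: HCl (3 M aq.), MeOH/THF, 40 °C
Reagents that add atoms: none
Why: Acid-catalysed acetal methanolysis of both ethers; the triflate is inert to acid, and the prenyl group, flanked by the methoxy group and the furan oxygen, has no ortho phenol with which to form a chroman, so mild acid should leave it intact.

Step 9
Reactants: 16 2-(2,4-dihydroxyphenyl)-6-methoxy-7-(3-methylbut-2-enyl)benzofuran-3-yl trifluoromethanesulfonate; 17 carbon monoxide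
Product: 18 3-hydroxy-9-methoxy-10-(3-methylbut-2-enyl)-6H-benzofuro[3,2-c]chromen-6-one (3-hydroxy-9-methoxy-10-prenylcoumestan)
Conditions: Pd(OAc)2 (5 mol %), dppp (1,3-bis(diphenylphosphino)propane, 6 mol %), CO (1 atm), Et3N, DMF, 70 °C
Reagents that add atoms: none
Why: Divalent palladium is reduced in the flask to zerovalent palladium, which inserts into the C3–O bond of the triflate to give a cationic benzofuran-3-yl palladium complex held by the chelating diphosphine. Carbon monoxide coordinates and migratory insertion forms the acylpalladium, creating the C3–C(=O) bond. The 2'-hydroxyl, with triethylamine as proton acceptor, then attacks the acyl carbon (or binds palladium and undergoes C–O reductive elimination), forming the lactone C–O bond and returning zerovalent palladium. The closest known reaction types are the palladium-catalysed alkoxycarbonylation of aryl and enol triflates and the carbonylative lactonisation of 3-halo-2-(2-hydroxyaryl)benzofurans to coumestans. The one ring formed, pyranone ring C, closes in a 6-exo-trig mode at the acyl carbon, with the geometry preset by the C2–C1' biaryl bond; no stereocentre is created. Site selectivity between the two phenols is secured by the substrate, since only the 2'-OH can reach the acylpalladium in a six-membered ring while the 4'-OH could react only between molecules. The prenyl alkene at C7 is too far from C3 for a Heck cyclisation, and capture of carbon monoxide is faster than any intermolecular insertion. A weak amine base keeps the phenoxide concentration low, so that attack of phenoxide on the sulfur of the triflate should not compete with oxidative addition.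

Step 10
Reactants: 18 3-hydroxy-9-methoxy-10-(3-methylbut-2-enyl)-6H-benzofuro[3,2-c]chromen-6-one
Product: 20 erypoegin F (2-(2,4-dihydroxyphenyl)-6-methoxy-7-(3-methylbut-2-enyl)benzofuran-3-carbaldehyde), via coumestan lactol 19 (not isolated)
Conditions: i-Bu2AlH (2.3 equiv), THF/CH2Cl2, −78 °C; aq. potassium sodium tartrate (KNaC4H4O6)
Reagents that add atoms: none
Why: Half-reduction of an aryl lactone to the lactol, as known for dihydrocoumarins and benzo[c]chromenones: the first equivalent of hydride is consumed by the phenol and the second adds to the carbonyl group, giving an aluminium hemiacetal that should persist at −78 °C. On hydrolysis lactol 19 opens to the hydroxy aldehyde, a vinylogous formate ester conjugated through the furan; the alkene and the aromatic rings are not touched by the hydride.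

## Compound list

1 | 3-methoxyphenol | COc1cccc(O)c1 | starting material
2 | 1-methoxy-3-(methoxymethoxy)benzene | COCOc1cccc(OC)c1 | intermediate
3 | 1-bromo-3-methylbut-2-ene (prenyl bromide) | CC(C)=CCBr | starting material
4 | [2-methoxy-6-(methoxymethoxy)phenyl]lithium | [Li]c1c(OC)cccc1OCOC | intermediate
5 | 1-methoxy-3-(methoxymethoxy)-2-(3-methylbut-2-enyl)benzene | COCOc1cccc(OC)c1CC=C(C)C | intermediate
6 | 2-chloro-N-methoxy-N-methylacetamide | CON(C)C(=O)CCl | starting material
7 | [4-methoxy-2-(methoxymethoxy)-3-(3-methylbut-2-enyl)phenyl]lithium | [Li]c1ccc(OC)c(CC=C(C)C)c1OCOC | intermediate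
8 | 2-chloro-1-[4-methoxy-2-(methoxymethoxy)-3-(3-methylbut-2-enyl)phenyl]ethanone | COCOc1c(C(=O)CCl)ccc(OC)c1CC=C(C)C | intermediate
9 | 2-chloro-1-[2-hydroxy-4-methoxy-3-(3-methylbut-2-enyl)phenyl]ethanone | COc1ccc(C(=O)CCl)c(O)c1CC=C(C)C | intermediate
10 | 6-methoxy-7-(3-methylbut-2-enyl)benzofuran-3(2H)-one | COc1ccc2c(c1CC=C(C)C)OCC2=O | intermediate
11 | 4-bromoresorcinol (4-bromobenzene-1,3-diol) | Oc1ccc(Br)c(O)c1 | starting material
12 | 1-bromo-2,4-bis(methoxymethoxy)benzene | COCOc1ccc(Br)c(OCOC)c1 | intermediate
13 | 2-[2,4-bis(methoxymethoxy)phenyl]-6-methoxy-7-(3-methylbut-2-enyl)benzofuran-3(2H)-one (racemic) | COCOc1ccc(C2Oc3c(CC=C(C)C)c(OC)ccc3C2=O)c(OCOC)c1 | intermediate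
14 | potassium 2-[2,4-bis(methoxymethoxy)phenyl]-6-methoxy-7-(3-methylbut-2-enyl)benzofuran-3-olate | [K+].[O-]c1c(-c2ccc(OCOC)cc2OCOC)oc2c(CC=C(C)C)c(OC)ccc12 | intermediate
15 | 2-[2,4-bis(methoxymethoxy)phenyl]-6-methoxy-7-(3-methylbut-2-enyl)benzofuran-3-yl trifluoromethanesulfonate | O=S(=O)(Oc1c(-c2ccc(OCOC)cc2OCOC)oc2c(CC=C(C)C)c(OC)ccc12)C(F)(F)F | intermediate
16 | 2-(2,4-dihydroxyphenyl)-6-methoxy-7-(3-methylbut-2-enyl)benzofuran-3-yl trifluoromethanesulfonate | O=S(=O)(Oc1c(-c2ccc(O)cc2O)oc2c(CC=C(C)C)c(OC)ccc12)C(F)(F)F | intermediate
17 | carbon monoxide | [C-]#[O+] | starting material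
18 | 3-hydroxy-9-methoxy-10-(3-methylbut-2-enyl)-6H-benzofuro[3,2-c]chromen-6-one | COc1ccc2c(c1CC=C(C)C)oc1-c3ccc(O)cc3OC(=O)c12 | intermediate
19 | 9-methoxy-10-(3-methylbut-2-enyl)-6H-benzofuro[3,2-c]chromene-3,6-diol (racemic lactol) | COc1ccc2c(c1CC=C(C)C)oc1-c3ccc(O)cc3OC(O)c12 | intermediate
20 | erypoegin F, 2-(2,4-dihydroxyphenyl)-6-methoxy-7-(3-methylbut-2-enyl)benzofuran-3-carbaldehyde | COc1ccc2c(C=O)c(-c3ccc(O)cc3O)oc2c1CC=C(C)C | target

## Step count and risk

Total: 10 steps. Longest linear sequence: 9 steps (steps 1 to 4 and 6 to 10, from 1 to 20); step 5 is a one-step branch.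

**Step 9 (key step).** The most likely failure is loss of the triflate before palladium inserts: phenoxide attack at sulfur (triflyl transfer to the 2'-oxygen) or hydrolysis would return the benzofuranone. Oxidative addition at the electron-rich, doubly flanked C3 may also be slow. Fallback: the sequence sets out from 15, with both phenols still protected, and separates the carbonylation from the ring closure. A palladium-catalysed methoxycarbonylation (Pd(OAc)2, dppp, CO, MeOH, Et3N, DMF) should give methyl 2-[2,4-bis(methoxymethoxy)phenyl]-6-methoxy-7-(3-methylbut-2-enyl)benzofuran-3-carboxylate F1. Acid in methanol then removes both acetals to give methyl 2-(2,4-dihydroxyphenyl)-6-methoxy-7-(3-methylbut-2-enyl)benzofuran-3-carboxylate F2, and warming F2 with a sulfonic acid closes the lactone by transesterification with the 2'-phenol. The sequence comes back to the route at 18.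

**Step 3.** Deprotonation at the benzylic and allylic CH2 of the prenyl group (lateral metalation) may compete with ring lithiation, and some lithiation ortho to the methoxy group is possible. The aryllithium may also deprotonate the chloroacetamide instead of adding to it. Fallback: the aryl–carbonyl bond is made by electrophilic acylation before any prenyl group is present, and the prenyl group is then built by sigmatropic and metathesis chemistry. The sequence sets out from 1. Ortho-acylation of 1 with acetic acid and BF3·OEt2 gives 1-(2-hydroxy-4-methoxyphenyl)ethanone F3 (paeonol), which is O-allylated (3-bromoprop-1-ene, K2CO3, acetone) to 1-[4-methoxy-2-(prop-2-enyloxy)phenyl]ethanone F4. Thermal Claisen rearrangement of F4 can go only to the one free ortho position and gives 1-[2-hydroxy-4-methoxy-3-(prop-2-enyl)phenyl]ethanone F5. Cross-metathesis of F5 with 2-methylbut-2-ene (second-generation Grubbs catalyst RuCl2(H2IMes)(PCy3)(=CHPh)) gives 1-[2-hydroxy-4-methoxy-3-(3-methylbut-2-enyl)phenyl]ethanone F6. Double silylation (Me3SiOTf, Et3N) gives [1-(4-methoxy-3-(3-methylbut-2-enyl)-2-(trimethylsilyloxy)phenyl)ethenyloxy]trimethylsilane F7. Chlorination of the silyl enol ether of F7 with N-chlorosuccinimide at low temperature gives 2-chloro-1-[4-methoxy-3-(3-methylbut-2-enyl)-2-(trimethylsilyloxy)phenyl]ethanone F8, and a desilylating work-up of F8 comes back to the route at 9, which the acetate half of step 4 closes to 10.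

**Step 6.** Base-induced aldol self-condensation of 10, slow coupling with the hindered electron-rich bromide, and autoxidation at C2 of the 3-hydroxybenzofuran tautomer of the product are the likely losses. Fallback: the sequence sets out from 10 and arylates an aromatic benzofuran C–H bond instead of an enolate. Acylation of 10 with 2,2-dimethylpropanoyl chloride and Et3N gives the enol ester 6-methoxy-7-(3-methylbut-2-enyl)benzofuran-3-yl 2,2-dimethylpropanoate F9. Its C2–H is then arylated with 12 by palladium-catalysed direct arylation of the benzofuran (Pd(OAc)2, PCy3·HBF4, pivalic acid, K2CO3, N,N-dimethylacetamide), which gives 2-[2,4-bis(methoxymethoxy)phenyl]-6-methoxy-7-(3-methylbut-2-enyl)benzofuran-3-yl 2,2-dimethylpropanoate F10. Methanolysis of the ester of F10 (K2CO3, MeOH, argon) comes back to the route at 13.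

**Step 10.** Collapse of the aluminium hemiacetal with loss of the phenoxide would expose the aldehyde to a second hydride and lead to over-reduction. The aluminium phenoxide formed from the 3-OH may also deactivate the lactone and stall the reaction. Fallback: the sequence sets out from 18 and passes through the alcohol oxidation level. Full reduction with LiAlH4 in THF gives 4-[3-(hydroxymethyl)-6-methoxy-7-(3-methylbut-2-enyl)benzofuran-2-yl]benzene-1,3-diol F11. Chemoselective oxidation of the heteroaryl carbinol of F11 with activated MnO2 comes back to the route at 20.

## Further compounds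

F1 | step 9 | methyl 2-[2,4-bis(methoxymethoxy)phenyl]-6-methoxy-7-(3-methylbut-2-enyl)benzofuran-3-carboxylate | COC(=O)c1c(-c2ccc(OCOC)cc2OCOC)oc2c(CC=C(C)C)c(OC)ccc12
F2 | step 9 | methyl 2-(2,4-dihydroxyphenyl)-6-methoxy-7-(3-methylbut-2-enyl)benzofuran-3-carboxylate | COC(=O)c1c(-c2ccc(O)cc2O)oc2c(CC=C(C)C)c(OC)ccc12
F3 | step 3 | 1-(2-hydroxy-4-methoxyphenyl)ethanone | CC(=O)c1ccc(OC)cc1O
F4 | step 3 | 1-[4-methoxy-2-(prop-2-enyloxy)phenyl]ethanone | CC(=O)c1ccc(OC)cc1OCC=C
F5 | step 3 | 1-[2-hydroxy-4-methoxy-3-(prop-2-enyl)phenyl]ethanone | CC(=O)c1ccc(OC)c(CC=C)c1O
F6 | step 3 | 1-[2-hydroxy-4-methoxy-3-(3-methylbut-2-enyl)phenyl]ethanone | CC(=O)c1ccc(OC)c(CC=C(C)C)c1O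
F7 | step 3 | [1-(4-methoxy-3-(3-methylbut-2-enyl)-2-(trimethylsilyloxy)phenyl)ethenyloxy]trimethylsilane | C=C(O[Si](C)(C)C)c1ccc(OC)c(CC=C(C)C)c1O[Si](C)(C)C
F8 | step 3 | 2-chloro-1-[4-methoxy-3-(3-methylbut-2-enyl)-2-(trimethylsilyloxy)phenyl]ethanone | C[Si](C)(C)Oc1c(C(=O)CCl)ccc(OC)c1CC=C(C)C
F9 | step 6 | 6-methoxy-7-(3-methylbut-2-enyl)benzofuran-3-yl 2,2-dimethylpropanoate | CC(C)(C)C(=O)Oc1coc2c(CC=C(C)C)c(OC)ccc12
F10 | step 6 | 2-[2,4-bis(methoxymethoxy)phenyl]-6-methoxy-7-(3-methylbut-2-enyl)benzofuran-3-yl 2,2-dimethylpropanoate | CC(C)(C)C(=O)Oc1c(-c2ccc(OCOC)cc2OCOC)oc2c(CC=C(C)C)c(OC)ccc12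
F11 | step 10 | 4-[3-(hydroxymethyl)-6-methoxy-7-(3-methylbut-2-enyl)benzofuran-2-yl]benzene-1,3-diol | COc1ccc2c(CO)c(-c3ccc(O)cc3O)oc2c1CC=C(C)C
A1 | alternative 1 | ethyl 2-[2,4-bis(methoxymethoxy)phenyl]-6-methoxy-7-(3-methylbut-2-enyl)benzofuran-3-carboxylate | CCOC(=O)c1c(-c2ccc(OCOC)cc2OCOC)oc2c(CC=C(C)C)c(OC)ccc12
A2 | alternative 1 | 2-bromo-1-iodo-4-methoxy-3-(3-methylbut-2-enyl)benzene | COc1ccc(I)c(Br)c1CC=C(C)C
A3 | alternative 1 | ethyl 3-[2,4-bis(methoxymethoxy)phenyl]-3-oxopropanoate | CCOC(=O)CC(=O)c1ccc(OCOC)cc1OCOC
A4 | alternative 2 | 2-[2,4-bis(methoxymethoxy)phenyl]-7-(3-methylbut-2-enyl)benzofuran-6-ol | COCOc1ccc(-c2cc3ccc(O)c(CC=C(C)C)c3o2)c(OCOC)c1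
A5 | alternative 2 | 5-[2,4-bis(methoxymethoxy)phenyl]-2-(6-methyl-2-oxohept-5-en-3-yl)furan-3-carbaldehyde | CC(=O)C(CC=C(C)C)c1oc(-c2ccc(OCOC)cc2OCOC)cc1C=O
A6 | alternative 3 | 6-methoxy-7-(3-methylbut-2-enyl)benzofuran | COc1ccc2ccoc2c1CC=C(C)C
A7 | alternative 3 | 2-[1-(tert-butyldimethylsilyloxy)-1-methoxy-5-methylhexa-1,4-dien-2-yl]-3-vinylfuran | COC(O[Si](C)(C)C(C)(C)C)=C(CC=C(C)C)c1occc1C=C
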